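**Plan**

- Rings: D is the 3,5-dihydroxyphenyl group; C, B and A are the benzo rings of the three trans-2,3-diaryl-2,3-dihydrobenzofurans, A carrying the styryl arm. The retrosynthesis cuts the stilbene C=C on C4 of ring A first, then in each dihydrobenzofuran (A, then B, then C) the O1–C2, C2–aryl and C3–C3a bonds.
- Enabling feature: C2 and C3 of every dihydrobenzofuran carry three different aryl groups (4-hydroxyphenyl on C2; on C3 the fused benzo ring through C3a and the neighbouring unit). Each C2–C3 pair is therefore an (E)-alkenylboronate that takes one aryl from boron (C2–aryl) and one from palladium (C3–C3a).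
- Forward: ring D alkenylboronate, then rings C, B and A by three rounds of conjunctive coupling, C–B oxidation, acid ring closure and chromium boryl olefination of the C4 aldehyde. One 2-bromoresorcinol aldehyde building block serves as rings C, B and A, and one titrated stock of 4-methoxyphenyllithium serves all three rounds.
- Stereochemistry: C3 of each ring comes from the chiral ferrocenyl diphosphine on palladium (one antipode for rings C and A, the other for ring B). C2 follows as trans in the reversible acid closure. The E-alkene comes from the final olefination.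
- Boron carries the mac diol, because pinacol esters of beta-substituted alkenylboronates are prone to direct Suzuki transfer. The styryl arm and the free phenols come last (BBr3 before the olefination, then silyl ethers and fluoride), because acid would cyclise a stilbene onto ring B or onto the C2 cation.

Key step: step 19

Abbreviations: MOM = methoxymethyl; TBS = tert-butyldimethylsilyl; B(mac) = boron esterified with cis-1,2-dimethylacenaphthene-1,2-diol; L = (Sp,Sp)-MandyPhos, 1,1′-bis[bis(4-methoxy-3,5-dimethylphenyl)phosphino]-2,2′-bis[(R)-α-(dimethylamino)benzyl]ferrocene, C64H74FeN2O4P2; ent-L = its mirror image; Ar* = 2-(1,3-dioxolan-2-yl)-4,6-bis(methoxymethoxy)phenyl; unit DC = (2R,3R)-3-(3,5-dimethoxyphenyl)-6-methoxy-2-(4-methoxyphenyl)-2,3-dihydrobenzofuran-4-yl; unit DCB = (2S,3S)-3-(unit DC)-6-methoxy-2-(4-methoxyphenyl)-2,3-dihydrobenzofuran-4-yl.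

Assumption: L is taken to send the arylpalladium to the alkene face that gives the 3R rings (C and A) and ent-L to the face that gives the 3S ring (B); should the first coupling show the opposite sense, the two antipodes change places.

**Route**

Step 1
Reactants: 1 acenaphthoquinone
Product: 2 cis-1,2-dimethyl-1,2-dihydroacenaphthylene-1,2-diol (meso; the mac diol)
Conditions: AlMe3 (3 equiv), toluene, 0 °C → rt; aq. HCl work-up; recrystallisation
Reagents that add atoms: trimethylaluminium, C[Al](C)C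
Why: Double 1,2-addition of methyl from AlMe3 to the 1,2-diketone, the second methyl being expected to enter anti to the aluminium alkoxide of the first adduct and so give the cis (meso) diol, with any trans diol left in the mother liquor.

Step 2
Reactants: 2 mac diol; 3 diisopropyl (dichloromethyl)boronate
Product: 4 (dichloromethyl)boronic acid mac ester, Cl2CH–B(mac)
Conditions: Et2O, rt; then evaporation of i-PrOH under vacuum
Reagents that add atoms: none
Why: Boronic ester exchange in which the cis-diol chelates boron and displaces two molecules of propan-2-ol that are removed by evaporation, the usual way from the diisopropyl ester to a (dichloromethyl)boronic diol ester.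

Step 3
Reactants: 5 3,5-dihydroxybenzaldehyde
Product: 6 3,5-bis(methoxymethoxy)benzaldehyde
Conditions: MOMCl (2.5 equiv), i-Pr2NEt (3 equiv), CH2Cl2, 0 °C → rt
Reagents that add atoms: chloromethyl methyl ether, COCCl
Why: Williamson-type O-alkylation of both phenols with MOMCl and a hindered amine, the aldehyde being inert.

Step 4
Reactants: 6 3,5-bis(methoxymethoxy)benzaldehyde
Product: 7 2-bromo-3,5-bis(methoxymethoxy)benzaldehyde
Conditions: NBS (1.05 equiv), MeCN, 0 °C → rt, dark
Reagents that add atoms: N-bromosuccinimide, O=C1CCC(=O)N1Br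
Why: Electrophilic aromatic bromination at C2, which is ortho to one MOM ether and para to the other and, unlike C4, not flanked by two alkoxy groups, the known outcome for 3,5-dialkoxybenzaldehydes, with NBS releasing no strong acid that would cleave the MOM ethers.

Step 5
Reactants: 7 2-bromo-3,5-bis(methoxymethoxy)benzaldehyde
Product: 8 2-[2-bromo-3,5-bis(methoxymethoxy)phenyl]-1,3-dioxolane (the ring bromide, Ar*–Br)
Conditions: Me3SiOCH2CH2OSiMe3 (1.5 equiv), Me3SiOSO2CF3 (5 mol%), CH2Cl2, −78 → −20 °C; then pyridine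
Reagents that add atoms: 1,2-bis(trimethylsilyloxy)ethane, C[Si](C)(C)OCCO[Si](C)(C)C
Why: Noyori acetalisation (silyl transfer from the bis-silyl glycol under catalytic silyl triflate at low temperature) masks the aldehyde without the protic acid and heat that would exchange the MOM ethers, and the dioxolane keeps the aldehyde away from the ate complex and from alkaline peroxide later on.

Step 6
Reactants: 9 3,4-dihydroxybenzaldehyde
Product: 10 3,4-bis(tert-butyldimethylsilyloxy)benzaldehyde
Conditions: TBSCl (2.4 equiv), imidazole (5 equiv), DMF, rt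
Reagents that add atoms: tert-butyldimethylsilyl chloride, CC(C)(C)[Si](C)(C)Cl
Why: Imidazole-mediated silylation of both catechol hydroxyls, silyl ethers being chosen because fluoride removes them at the end without acid.

Step 7
Reactants: 10 3,4-bis(tert-butyldimethylsilyloxy)benzaldehyde
Product: 11 [3,4-bis(tert-butyldimethylsilyloxy)phenyl]methanol
Conditions: NaBH4, MeOH/THF, 0 °C
Reagents that add atoms: none
Why: Borohydride reduction of the aryl aldehyde to the benzylic alcohol, which aryl silyl ethers tolerate at 0 °C.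

Step 8
Reactants: 11 [3,4-bis(tert-butyldimethylsilyloxy)phenyl]methanol
Product: 12 diethyl [3,4-bis(tert-butyldimethylsilyloxy)benzyl]phosphonate
Conditions: ZnI2 (1.5 equiv), P(OEt)3 (3 equiv), THF, reflux
Reagents that add atoms: triethyl phosphite, CCOP(OCC)OCC
Why: ZnI2-mediated direct phosphonylation of an electron-rich benzylic alcohol with triethyl phosphite (a Michaelis–Arbuzov-type transfer), which avoids isolating the labile benzylic halide.

Step 9
Reactants: 13 3,5-dimethoxybenzaldehyde; 4 Cl2CH–B(mac)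
Product: 14 (E)-2-(3,5-dimethoxyphenyl)ethenylboronic acid mac ester
Conditions: 4 (2 equiv), CrCl2 (8 equiv), LiI (4 equiv), THF, rt
Reagents that add atoms: none
Why: Takai–Utimoto-type boryl olefination in which CrCl2 turns the geminal dihalide 4 into a geminal dichromium species that adds to the aldehyde and eliminates to the (E)-alkenylboronate, the diol on boron being a spectator.

Step 10
Reactants: 15 4-bromoanisole
Product: 16 4-methoxyphenyllithium (titrated stock solution in Et2O, kept under argon at −20 °C and re-titrated before each use)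
Conditions: t-BuLi (2.0 equiv, pentane), Et2O, −78 °C, 1 h, then 0 °C; titration
Reagents that add atoms: tert-butyllithium, [Li]C(C)(C)C
Why: Bromine–lithium exchange on the aryl bromide, the second equivalent of t-BuLi destroying the tert-butyl bromide formed (E2 to isobutane, 2-methylpropene and LiBr), so that the stock holds no alkyl halide and can be dosed exactly into each of the three ate-complex formations.

Step 11
Reactants: 14 (E)-2-(3,5-dimethoxyphenyl)ethenylboronic acid mac ester; 16 4-methoxyphenyllithium; 8 ring bromide Ar*–Br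
Product: 19 (1R,2R)-2-(3,5-dimethoxyphenyl)-2-[2-(1,3-dioxolan-2-yl)-4,6-bis(methoxymethoxy)phenyl]-1-(4-methoxyphenyl)ethanol, via lithium ate complex 17 (not isolated), via secondary B(mac) boronate 18 (not isolated)
Conditions: 16 (1.05 equiv, Et2O solution), 14, Et2O, −78 °C → rt; solvent swap to THF; 8 (1.2 equiv), Pd(OAc)2 (3 mol%), L C64H74FeN2O4P2 (3.6 mol%), KOSO2CF3 (3 equiv), 60 °C; then NaOH (3 M aq), H2O2 (30%), 0 °C → rt
Reagents that add atoms: hydrogen peroxide, OO
Why: Palladium-catalysed conjunctive cross-coupling in which 16 adds to boron of 14, the arylpalladium from 8 binds the alkene of ate complex 17 and triggers anti 1,2-migration of the 4-methoxyphenyl group from boron to C-alpha while ring C bonds to C-beta, L choosing the alkene face (C-beta R) and the E-geometry fixing C-alpha relative to it, after which alkaline H2O2 replaces boron by OH with retention.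

Step 12
Reactants: 19 the (1R,2R) alcohol
Product: 20 (2R,3R)-3-(3,5-dimethoxyphenyl)-6-hydroxy-2-(4-methoxyphenyl)-2,3-dihydrobenzofuran-4-carbaldehyde
Conditions: HCl (2 M) in MeOH/THF/H2O (4:4:1), 45 °C
Reagents that add atoms: water, O
Why: Brønsted acid removes both MOM groups (as dimethoxymethane) and the dioxolane and ionises the 4-methoxybenzylic alcohol, and 5-exo capture of the cation by the ortho oxygen closes the dihydrobenzofuran, whose C2 aryl settles trans to the C3 aryl under the reversible conditions, so that C2 is set by C3.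

Step 13
Reactants: 20 the 6-hydroxy aldehyde
Product: 21 (2R,3R)-3-(3,5-dimethoxyphenyl)-6-methoxy-2-(4-methoxyphenyl)-2,3-dihydrobenzofuran-4-carbaldehyde (unit DC carbaldehyde)
Conditions: MeI (3 equiv), K2CO3, acetone, 50 °C
Reagents that add atoms: iodomethane, CI
Why: Williamson methylation of the only free phenol, needed so that no acidic proton meets the aryllithium of the next round, K2CO3 being too weak to touch the benzylic C2 and C3 hydrogens.

Step 14
Reactants: 21 unit DC carbaldehyde; 4 Cl2CH–B(mac)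
Product: 22 (E)-2-(unit DC)ethenylboronic acid mac ester
Conditions: 4 (2 equiv), CrCl2 (8 equiv), LiI (4 equiv), THF, rt
Reagents that add atoms: none
Why: Takai–Utimoto-type boryl olefination as in step 9, E-selective and run under neutral conditions, so the trans ring is not disturbed.

Step 15
Reactants: 22 (E)-2-(unit DC)ethenylboronic acid mac ester; 16 4-methoxyphenyllithium; 8 ring bromide Ar*–Br
Product: 25 (1S,2S)-2-(unit DC)-2-Ar*-1-(4-methoxyphenyl)ethanol, via lithium ate complex 23 (not isolated), via secondary B(mac) boronate 24 (not isolated)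
Conditions: 16 (1.05 equiv, Et2O solution), 22, Et2O/THF, −78 °C → rt; solvent swap to THF; 8 (1.2 equiv), Pd(OAc)2 (5 mol%), ent-L C64H74FeN2O4P2 (6 mol%), KOSO2CF3 (3 equiv), 60 °C; then NaOH (3 M aq), H2O2 (30%), 0 °C → rt
Reagents that add atoms: hydrogen peroxide, OO
Why: The same conjunctive cross-coupling and stereoretentive oxidation as in step 11, now with ent-L so that the new C-beta is S against whatever bias the resident 2R,3R ring exerts (catalyst control), the anti shift across the E-alkene again fixing C-alpha.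

Step 16
Reactants: 25 the (1S,2S) alcohol
Product: 26 (2S,3S)-3-(unit DC)-6-hydroxy-2-(4-methoxyphenyl)-2,3-dihydrobenzofuran-4-carbaldehyde
Conditions: HCl (2 M) in MeOH/THF/H2O (4:4:1), 45 °C
Reagents that add atoms: water, O
Why: The same acid cascade as in step 12 (MOM and dioxolane cleavage, ionisation, 5-exo capture by oxygen), the new ring settling trans with C2 following C3 (2S,3S), while the existing ring can only re-close to its own trans form because its C3 is untouched.

Step 17
Reactants: 26 the 6-hydroxy aldehyde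
Product: 27 (2S,3S)-3-(unit DC)-6-methoxy-2-(4-methoxyphenyl)-2,3-dihydrobenzofuran-4-carbaldehyde (unit DCB carbaldehyde)
Conditions: MeI (3 equiv), K2CO3, acetone, 50 °C
Reagents that add atoms: iodomethane, CI
Why: Williamson methylation of the free phenol as in step 13.

Step 18
Reactants: 27 unit DCB carbaldehyde; 4 Cl2CH–B(mac)
Product: 28 (E)-2-(unit DCB)ethenylboronic acid mac ester
Conditions: 4 (2 equiv), CrCl2 (8 equiv), LiI (4 equiv), THF, rt
Reagents that add atoms: none
Why: Takai–Utimoto-type boryl olefination as in step 9 gives the (E)-alkenylboronate that the key step needs.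

Step 19
Reactants: 28 (E)-2-(unit DCB)ethenylboronic acid mac ester; 16 4-methoxyphenyllithium; 8 ring bromide Ar*–Br
Product: 30 (1R,2R)-2-(unit DCB)-2-Ar*-1-(4-methoxyphenyl)ethylboronic acid mac ester, via lithium ate complex 29 (not isolated)
Conditions: 16 (1.05 equiv, Et2O solution), 28, Et2O/THF, −78 °C → rt; solvent swap to THF; 8 (1.3 equiv), Pd(OAc)2 (5 mol%), L C64H74FeN2O4P2 (6 mol%), KOSO2CF3 (3 equiv), 60 °C; non-oxidative work-up, chromatography
Reagents that add atoms: none
Why: 4-Methoxyphenyllithium 16 adds to boron of 28 to give the four-coordinate boronate 29; oxidative addition of 8 to zerovalent palladium and removal of bromide by KOSO2CF3 leave a cationic divalent arylpalladium that binds the alkene, whereupon the 4-methoxyphenyl group shifts from boron to C-alpha anti to palladium and reductive elimination joins C-beta to ring A. The closest known reaction type is the palladium-catalysed enantioselective conjunctive cross-coupling of beta-substituted alkenyl B(mac) ate complexes with aryl electrophiles, used here with a bromide that has two ortho substituents. No ring is closed: the step makes the C2–aryl and C3–C3a bonds of the future ring A dihydrobenzofuran and two stereocentres. C-beta (later C3, R) is set by the alkene face that the ligand-bound palladium takes, under catalyst control over the two resident rings, and C-alpha (later C2) by the anti-stereospecific shift across the E-alkene. The step needs the conjunctive path to outrun direct Suzuki transfer from boron and needs the metal to meet no second alkene or free carbonyl; the mac diol on boron, the dioxolane in place of a styryl or formyl group and the triflate salt that scavenges bromide secure this. Only C3 has to come out right, since step 21 re-forms C2 as trans.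

Step 20
Reactants: 30 the (1R,2R) secondary boronate
Product: 31 (1R,2R)-2-(unit DCB)-2-Ar*-1-(4-methoxyphenyl)ethanol
Conditions: NaOH (3 M aq), H2O2 (30%), THF, 0 °C → rt
Reagents that add atoms: hydrogen peroxide, OO
Why: Alkaline peroxide oxidation of the secondary boronic ester, a 1,2-shift of carbon from boron to oxygen that retains configuration, with ethers, acetals and the dihydrobenzofurans inert.

Step 21
Reactants: 31 the (1R,2R) alcohol
Product: 32 (2R,3R)-3-(unit DCB)-6-hydroxy-2-(4-methoxyphenyl)-2,3-dihydrobenzofuran-4-carbaldehyde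
Conditions: HCl (2 M) in MeOH/THF/H2O (4:4:1), 45 °C
Reagents that add atoms: water, O
Why: Acid cascade as in steps 12 and 16, the cation at C2 being captured 5-exo by the ring A oxygen to give the trans (2R,3R) ring, with no alkene present that could intercept the cation and the second MOM ether leaving the C6 phenol free.

Step 22
Reactants: 32 the tris(dihydrobenzofuran) hydroxy aldehyde
Product: 33 octaphenol aldehyde (all seven methyl ethers of 32 cleaved)
Conditions: BBr3 (20 equiv), CH2Cl2, −78 °C → rt; then H2O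
Reagents that add atoms: none
Why: BBr3 demethylation of the seven aryl methyl ethers (bromide attacks the methyl of the boron-bound ether) at a stage that has no stilbene for acid to cyclise onto ring B, the aldehyde returning on aqueous work-up.

Step 23
Reactants: 33 octaphenol aldehyde
Product: 34 octakis(tert-butyldimethylsilyl) ether of 33
Conditions: TBSCl (10 equiv), imidazole (24 equiv), DMF, rt; then t-BuMe2SiOSO2CF3 (4 equiv), 0 °C → rt
Reagents that add atoms: tert-butyldimethylsilyl chloride, CC(C)(C)[Si](C)(C)Cl; tert-butyldimethylsilyl trifluoromethanesulfonate, CC(C)(C)[Si](C)(C)OS(=O)(=O)C(F)(F)F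
Why: Imidazole-mediated silylation covers the bulk of the eight phenols and the more electrophilic silyl triflate, added to the same flask, caps any phenol still free, so that one fully silylated, soluble aldehyde without acidic protons goes into the olefination.

Step 24
Reactants: 34 octasilyl aldehyde; 12 diethyl [3,4-bis(tert-butyldimethylsilyloxy)benzyl]phosphonate
Product: 35 decakis(tert-butyldimethylsilyl) ether of the target, (E)-stilbene
Conditions: 12 (2 equiv), KN(SiMe3)2 (2 equiv), THF, −78 °C; then 34, −78 °C → rt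
Reagents that add atoms: none
Why: Horner–Wadsworth–Emmons olefination with a semi-stabilised benzylic phosphonate anion, whose reversible addition funnels into the (E)-stilbene, the hindered amide base leaving aryl silyl ethers alone at low temperature.

Step 25
Reactants: 35 decasilyl ether
Product: 36 CNP0099535.1, (2R,3R)-4-[(E)-2-(3,4-dihydroxyphenyl)ethenyl]-3-{(2S,3S)-3-[(2R,3R)-3-(3,5-dihydroxyphenyl)-6-hydroxy-2-(4-hydroxyphenyl)-2,3-dihydrobenzofuran-4-yl]-6-hydroxy-2-(4-hydroxyphenyl)-2,3-dihydrobenzofuran-4-yl}-2-(4-hydroxyphenyl)-2,3-dihydrobenzofuran-6-ol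
Conditions: Bu4NF (12 equiv), AcOH (12 equiv), THF, 0 °C → rt
Reagents that add atoms: none
Why: Fluoride-induced cleavage of all ten aryl silyl ethers under acetic acid buffering, so that neither acid (stilbene cyclisation) nor free base (catechol oxidation) meets the product.

**Compound list**

1 | acenaphthoquinone | O=C1C(=O)c2cccc3cccc1c23 | starting material
2 | cis-1,2-dimethyl-1,2-dihydroacenaphthylene-1,2-diol (mac diol, meso) | C[C@]1(O)c2cccc3cccc(c23)[C@@]1(C)O | intermediate
3 | diisopropyl (dichloromethyl)boronate | CC(C)OB(OC(C)C)C(Cl)Cl | starting material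
4 | (dichloromethyl)boronic acid mac ester | ClC(Cl)B1O[C@@]2(C)c3cccc4cccc(c34)[C@@]2(C)O1 | intermediate
5 | 3,5-dihydroxybenzaldehyde | O=Cc1cc(O)cc(O)c1 | starting material
6 | 3,5-bis(methoxymethoxy)benzaldehyde | O=Cc1cc(OCOC)cc(OCOC)c1 | intermediate
7 | 2-bromo-3,5-bis(methoxymethoxy)benzaldehyde | O=Cc1cc(OCOC)cc(OCOC)c1Br | intermediate
8 | 2-[2-bromo-3,5-bis(methoxymethoxy)phenyl]-1,3-dioxolane | COCOc1cc(OCOC)c(Br)c(C2OCCO2)c1 | intermediate
9 | 3,4-dihydroxybenzaldehyde | O=Cc1ccc(O)c(O)c1 | starting material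
10 | 3,4-bis(tert-butyldimethylsilyloxy)benzaldehyde | O=Cc1ccc(O[Si](C)(C)C(C)(C)C)c(O[Si](C)(C)C(C)(C)C)c1 | intermediate
11 | [3,4-bis(tert-butyldimethylsilyloxy)phenyl]methanol | OCc1ccc(O[Si](C)(C)C(C)(C)C)c(O[Si](C)(C)C(C)(C)C)c1 | intermediate
12 | diethyl [3,4-bis(tert-butyldimethylsilyloxy)benzyl]phosphonate | CCOP(=O)(Cc1ccc(O[Si](C)(C)C(C)(C)C)c(O[Si](C)(C)C(C)(C)C)c1)OCC | intermediate
13 | 3,5-dimethoxybenzaldehyde | COc1cc(C=O)cc(OC)c1 | starting material
14 | (E)-2-(3,5-dimethoxyphenyl)ethenylboronic acid mac ester | COc1cc(/C=C/B2O[C@@]3(C)c4cccc5cccc(c45)[C@@]3(C)O2)cc(OC)c1 | intermediate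
15 | 4-bromoanisole | COc1ccc(Br)cc1 | starting material
16 | 4-methoxyphenyllithium (titrated stock solution in Et2O) | [Li]c1ccc(OC)cc1 | intermediate
17 | lithium [(E)-2-(3,5-dimethoxyphenyl)ethenyl](4-methoxyphenyl)borate of the mac diol (ate complex) | [Li+].COc1cc(/C=C/[B-]2(c3ccc(OC)cc3)O[C@@]3(C)c4cccc5cccc(c45)[C@@]3(C)O2)cc(OC)c1 | intermediate
18 | (1R,2R)-2-(3,5-dimethoxyphenyl)-2-[2-(1,3-dioxolan-2-yl)-4,6-bis(methoxymethoxy)phenyl]-1-(4-methoxyphenyl)ethylboronic acid mac ester | COCOc1cc(OCOC)c([C@@H](c2cc(OC)cc(OC)c2)[C@H](c2ccc(OC)cc2)B2O[C@@]3(C)c4cccc5cccc(c45)[C@@]3(C)O2)c(C2OCCO2)c1 | intermediate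
19 | (1R,2R)-2-(3,5-dimethoxyphenyl)-2-[2-(1,3-dioxolan-2-yl)-4,6-bis(methoxymethoxy)phenyl]-1-(4-methoxyphenyl)ethanol | COCOc1cc(OCOC)c([C@@H](c2cc(OC)cc(OC)c2)[C@H](c2ccc(OC)cc2)O)c(C2OCCO2)c1 | intermediate
20 | (2R,3R)-3-(3,5-dimethoxyphenyl)-6-hydroxy-2-(4-methoxyphenyl)-2,3-dihydrobenzofuran-4-carbaldehyde | O=Cc1cc(O)cc2c1[C@@H](c1cc(OC)cc(OC)c1)[C@H](c1ccc(OC)cc1)O2 | intermediate
21 | (2R,3R)-3-(3,5-dimethoxyphenyl)-6-methoxy-2-(4-methoxyphenyl)-2,3-dihydrobenzofuran-4-carbaldehyde | O=Cc1cc(OC)cc2c1[C@@H](c1cc(OC)cc(OC)c1)[C@H](c1ccc(OC)cc1)O2 | intermediate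
22 | (E)-2-[(2R,3R)-3-(3,5-dimethoxyphenyl)-6-methoxy-2-(4-methoxyphenyl)-2,3-dihydrobenzofuran-4-yl]ethenylboronic acid mac ester | B1(O[C@@]2(C)c3cccc4cccc(c34)[C@@]2(C)O1)/C=C/c1cc(OC)cc2c1[C@@H](c1cc(OC)cc(OC)c1)[C@H](c1ccc(OC)cc1)O2 | intermediate
23 | lithium ate complex of 22 with 4-methoxyphenyl on boron | [Li+].COc1ccc([B-]2(/C=C/c3cc(OC)cc4c3[C@@H](c3cc(OC)cc(OC)c3)[C@H](c3ccc(OC)cc3)O4)O[C@@]3(C)c4cccc5cccc(c45)[C@@]3(C)O2)cc1 | intermediate
24 | (1S,2S)-2-(unit DC)-2-[2-(1,3-dioxolan-2-yl)-4,6-bis(methoxymethoxy)phenyl]-1-(4-methoxyphenyl)ethylboronic acid mac ester | COCOc1cc(OCOC)c([C@@H]([C@@H](c2ccc(OC)cc2)B2O[C@@]3(C)c4cccc5cccc(c45)[C@@]3(C)O2)c2cc(OC)cc3c2[C@@H](c2cc(OC)cc(OC)c2)[C@H](c2ccc(OC)cc2)O3)c(C2OCCO2)c1 | intermediate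
25 | (1S,2S)-2-(unit DC)-2-[2-(1,3-dioxolan-2-yl)-4,6-bis(methoxymethoxy)phenyl]-1-(4-methoxyphenyl)ethanol | COCOc1cc(OCOC)c([C@@H]([C@@H](c2ccc(OC)cc2)O)c2cc(OC)cc3c2[C@@H](c2cc(OC)cc(OC)c2)[C@H](c2ccc(OC)cc2)O3)c(C2OCCO2)c1 | intermediate
26 | (2S,3S)-3-(unit DC)-6-hydroxy-2-(4-methoxyphenyl)-2,3-dihydrobenzofuran-4-carbaldehyde | COc1ccc([C@H]2Oc3cc(O)cc(C=O)c3[C@@H]2c2cc(OC)cc3c2[C@@H](c2cc(OC)cc(OC)c2)[C@H](c2ccc(OC)cc2)O3)cc1 | intermediate
27 | (2S,3S)-3-(unit DC)-6-methoxy-2-(4-methoxyphenyl)-2,3-dihydrobenzofuran-4-carbaldehyde | COc1ccc([C@H]2Oc3cc(OC)cc(C=O)c3[C@@H]2c2cc(OC)cc3c2[C@@H](c2cc(OC)cc(OC)c2)[C@H](c2ccc(OC)cc2)O3)cc1 | intermediate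
28 | (E)-2-(unit DCB)ethenylboronic acid mac ester | COc1ccc([C@H]2Oc3cc(OC)cc(/C=C/B4O[C@@]5(C)c6cccc7cccc(c67)[C@@]5(C)O4)c3[C@@H]2c2cc(OC)cc3c2[C@@H](c2cc(OC)cc(OC)c2)[C@H](c2ccc(OC)cc2)O3)cc1 | intermediate
29 | lithium ate complex of 28 with 4-methoxyphenyl on boron | [Li+].COc1ccc([C@H]2Oc3cc(OC)cc(/C=C/[B-]4(c5ccc(OC)cc5)O[C@@]5(C)c6cccc7cccc(c67)[C@@]5(C)O4)c3[C@@H]2c2cc(OC)cc3c2[C@@H](c2cc(OC)cc(OC)c2)[C@H](c2ccc(OC)cc2)O3)cc1 | intermediate
30 | (1R,2R)-2-(unit DCB)-2-[2-(1,3-dioxolan-2-yl)-4,6-bis(methoxymethoxy)phenyl]-1-(4-methoxyphenyl)ethylboronic acid mac ester | COc1ccc([C@H]2Oc3cc(OC)cc([C@@H]([C@H](c4ccc(OC)cc4)B4O[C@@]5(C)c6cccc7cccc(c67)[C@@]5(C)O4)c4c(OCOC)cc(OCOC)cc4C4OCCO4)c3[C@@H]2c2cc(OC)cc3c2[C@@H](c2cc(OC)cc(OC)c2)[C@H](c2ccc(OC)cc2)O3)cc1 | intermediate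
31 | (1R,2R)-2-(unit DCB)-2-[2-(1,3-dioxolan-2-yl)-4,6-bis(methoxymethoxy)phenyl]-1-(4-methoxyphenyl)ethanol | COc1ccc([C@H]2Oc3cc(OC)cc([C@@H]([C@H](c4ccc(OC)cc4)O)c4c(OCOC)cc(OCOC)cc4C4OCCO4)c3[C@@H]2c2cc(OC)cc3c2[C@@H](c2cc(OC)cc(OC)c2)[C@H](c2ccc(OC)cc2)O3)cc1 | intermediate
32 | (2R,3R)-3-(unit DCB)-6-hydroxy-2-(4-methoxyphenyl)-2,3-dihydrobenzofuran-4-carbaldehyde | COc1ccc([C@H]2Oc3cc(OC)cc([C@@H]4c5c(C=O)cc(O)cc5O[C@H]4c4ccc(OC)cc4)c3[C@@H]2c2cc(OC)cc3c2[C@@H](c2cc(OC)cc(OC)c2)[C@H](c2ccc(OC)cc2)O3)cc1 | intermediate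
33 | octaphenol aldehyde (32 with all seven methyl ethers cleaved) | Oc1ccc([C@H]2Oc3cc(O)cc([C@@H]4c5c(C=O)cc(O)cc5O[C@H]4c4ccc(O)cc4)c3[C@@H]2c2cc(O)cc3c2[C@@H](c2cc(O)cc(O)c2)[C@H](c2ccc(O)cc2)O3)cc1 | intermediate
34 | octakis(tert-butyldimethylsilyl) ether of 33 | CC(C)(C)[Si](C)(C)Oc1ccc([C@H]2Oc3cc(O[Si](C)(C)C(C)(C)C)cc([C@@H]4c5c(C=O)cc(O[Si](C)(C)C(C)(C)C)cc5O[C@H]4c4ccc(O[Si](C)(C)C(C)(C)C)cc4)c3[C@@H]2c2cc(O[Si](C)(C)C(C)(C)C)cc3c2[C@@H](c2cc(O[Si](C)(C)C(C)(C)C)cc(O[Si](C)(C)C(C)(C)C)c2)[C@H](c2ccc(O[Si](C)(C)C(C)(C)C)cc2)O3)cc1 | intermediate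
35 | decakis(tert-butyldimethylsilyl) ether of the target | CC(C)(C)[Si](C)(C)Oc1ccc([C@H]2Oc3cc(O[Si](C)(C)C(C)(C)C)cc([C@@H]4c5c(/C=C/c6ccc(O[Si](C)(C)C(C)(C)C)c(O[Si](C)(C)C(C)(C)C)c6)cc(O[Si](C)(C)C(C)(C)C)cc5O[C@H]4c4ccc(O[Si](C)(C)C(C)(C)C)cc4)c3[C@@H]2c2cc(O[Si](C)(C)C(C)(C)C)cc3c2[C@@H](c2cc(O[Si](C)(C)C(C)(C)C)cc(O[Si](C)(C)C(C)(C)C)c2)[C@H](c2ccc(O[Si](C)(C)C(C)(C)C)cc2)O3)cc1 | intermediate
36 | CNP0099535.1 | Oc1ccc([C@H]2Oc3cc(O)cc([C@@H]4c5c(/C=C/c6ccc(O)c(O)c6)cc(O)cc5O[C@H]4c4ccc(O)cc4)c3[C@@H]2c2cc(O)cc3c2[C@@H](c2cc(O)cc(O)c2)[C@H](c2ccc(O)cc2)O3)cc1 | target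

**Summary**

Total step count: 25. Longest linear sequence: 18 steps (steps 3–5 and 11–25, or equally steps 1, 2, 9 and 11–25).

**Steps most likely to fail**

1. Step 19 (the same risk applies to steps 11 and 15). The hindered arylpalladium from 8 may engage the beta-aryl alkenylboronate too slowly. Direct Suzuki transfer of the anisyl or alkenyl group, protodeboronation, or loss of face control against the two resident rings could then take over.
Fallback, from aldehyde 27 back to alcohol 31, making the two bonds one at a time by carbonyl chemistry: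
   - Bromine–lithium exchange on 8 (n-BuLi, THF, −78 °C) and addition to 27 should give the diaryl carbinol (unit DCB)(Ar*)methanol F1.
   - Dess–Martin oxidation should give the diaryl ketone F2.
   - Corey–Chaykovsky methylenation (Me3SI, KOt-Bu, DMSO/THF) should give the 2,2-diaryloxirane F3.
   - ZnI2-promoted Meinwald rearrangement (hydride shift) should give the diarylacetaldehyde F4.
   - Addition of 4-MeOC6H4MgBr should give 31 as a mixture at both new carbons.
   - The carbinol centre is erased in step 21; the C3 epimers would be separated by chromatography at the stage of 32. Catalyst control of C3 is given up in this detour.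

2. Step 21 (likewise steps 12 and 16). The benzylic alcohol may ionise before the neighbouring oxygen is ready. The cation could then lose the C3 hydrogen (scrambling the centre set in step 19), alkylate a resorcinol-type ring, or the two rings already present could open and re-close.
Fallback, from alkenylboronate 28 back to octaphenol 33, closing the ring by joining the carbinol oxygen to the arene with retention at C2, so that no cation is needed:
   - Purchased 3-chloro-5-methoxybenzaldehyde is brominated para to the methoxy group (NBS, MeCN) to 2-bromo-3-chloro-5-methoxybenzaldehyde F5.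
   - Acetalisation (ethylene glycol, TsOH, toluene, reflux) gives 2-(2-bromo-3-chloro-5-methoxyphenyl)-1,3-dioxolane F6.
   - Under the conditions of step 19, 28, 16 and F6 (C–Br reacts, C–Cl stays) should give the chloroaryl secondary boronate F7.
   - NaOH/H2O2 should give the chloroaryl alcohol F8 with retention.
   - Palladium-catalysed intramolecular aryl ether formation (Pd(OAc)2, 2-(di-tert-butylphosphino)-1,1′-binaphthyl, Cs2CO3, toluene, 80 °C) should turn the anti adduct directly into the trans dihydrobenzofuran dioxolane F9.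
   - Mild aqueous acid (HCl, THF, rt) frees the 6-methoxy aldehyde F10.
   - BBr3 as in step 22 cleaves its eight methyl ethers to 33.

3. Step 22. BBr3 and bromide may open the three benzylic ether rings, leave some of the seven methyl ethers in place, or promote Friedel–Crafts attack on the boron-bound aldehyde.
Fallback, from 32 back to the target 36, carrying the methyl ethers through the olefination and removing them last with a nucleophile under basic conditions:
   - Horner–Wadsworth–Emmons reaction of 32 with 12 (3 equiv KN(SiMe3)2, the ring A phenol carried as its phenoxide) should give the heptamethyl bis-silyl stilbene F11.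
   - NaSEt (large excess) in DMF at 140 °C should cleave the seven methyl ethers by SN2 attack at methyl and strip the two silyl ethers, giving 36 without any acid.

Further compounds
F1 | step 19 | (unit DCB)[2-(1,3-dioxolan-2-yl)-4,6-bis(methoxymethoxy)phenyl]methanol (both carbinol epimers) | COc1ccc([C@H]2Oc3cc(OC)cc(C(O)c4c(OCOC)cc(OCOC)cc4C4OCCO4)c3[C@@H]2c2cc(OC)cc3c2[C@@H](c2cc(OC)cc(OC)c2)[C@H](c2ccc(OC)cc2)O3)cc1
F2 | step 19 | (unit DCB) [2-(1,3-dioxolan-2-yl)-4,6-bis(methoxymethoxy)phenyl] ketone | COc1ccc([C@H]2Oc3cc(OC)cc(C(=O)c4c(OCOC)cc(OCOC)cc4C4OCCO4)c3[C@@H]2c2cc(OC)cc3c2[C@@H](c2cc(OC)cc(OC)c2)[C@H](c2ccc(OC)cc2)O3)cc1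
F3 | step 19 | 2-(unit DCB)-2-[2-(1,3-dioxolan-2-yl)-4,6-bis(methoxymethoxy)phenyl]oxirane (both epimers) | COc1ccc([C@H]2Oc3cc(OC)cc(C4(CO4)c4c(OCOC)cc(OCOC)cc4C4OCCO4)c3[C@@H]2c2cc(OC)cc3c2[C@@H](c2cc(OC)cc(OC)c2)[C@H](c2ccc(OC)cc2)O3)cc1
F4 | step 19 | 2-(unit DCB)-2-[2-(1,3-dioxolan-2-yl)-4,6-bis(methoxymethoxy)phenyl]acetaldehyde (both epimers) | COc1ccc([C@H]2Oc3cc(OC)cc(C(C=O)c4c(OCOC)cc(OCOC)cc4C4OCCO4)c3[C@@H]2c2cc(OC)cc3c2[C@@H](c2cc(OC)cc(OC)c2)[C@H](c2ccc(OC)cc2)O3)cc1
F5 | step 21 | 2-bromo-3-chloro-5-methoxybenzaldehyde | COc1cc(Cl)c(Br)c(C=O)c1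
F6 | step 21 | 2-(2-bromo-3-chloro-5-methoxyphenyl)-1,3-dioxolane | COc1cc(Cl)c(Br)c(C2OCCO2)c1
F7 | step 21 | (1R,2R)-2-(unit DCB)-2-[2-chloro-6-(1,3-dioxolan-2-yl)-4-methoxyphenyl]-1-(4-methoxyphenyl)ethylboronic acid mac ester | COc1ccc([C@H]2Oc3cc(OC)cc([C@@H]([C@H](c4ccc(OC)cc4)B4O[C@@]5(C)c6cccc7cccc(c67)[C@@]5(C)O4)c4c(Cl)cc(OC)cc4C4OCCO4)c3[C@@H]2c2cc(OC)cc3c2[C@@H](c2cc(OC)cc(OC)c2)[C@H](c2ccc(OC)cc2)O3)cc1
F8 | step 21 | (1R,2R)-2-(unit DCB)-2-[2-chloro-6-(1,3-dioxolan-2-yl)-4-methoxyphenyl]-1-(4-methoxyphenyl)ethanol | COc1ccc([C@H]2Oc3cc(OC)cc([C@@H]([C@H](c4ccc(OC)cc4)O)c4c(Cl)cc(OC)cc4C4OCCO4)c3[C@@H]2c2cc(OC)cc3c2[C@@H](c2cc(OC)cc(OC)c2)[C@H](c2ccc(OC)cc2)O3)cc1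
F9 | step 21 | (2R,3R)-3-(unit DCB)-4-(1,3-dioxolan-2-yl)-6-methoxy-2-(4-methoxyphenyl)-2,3-dihydrobenzofuran | COc1ccc([C@H]2Oc3cc(OC)cc([C@@H]4c5c(C6OCCO6)cc(OC)cc5O[C@H]4c4ccc(OC)cc4)c3[C@@H]2c2cc(OC)cc3c2[C@@H](c2cc(OC)cc(OC)c2)[C@H](c2ccc(OC)cc2)O3)cc1
F10 | step 21 | (2R,3R)-3-(unit DCB)-6-methoxy-2-(4-methoxyphenyl)-2,3-dihydrobenzofuran-4-carbaldehyde | COc1ccc([C@H]2Oc3cc(OC)cc([C@@H]4c5c(C=O)cc(OC)cc5O[C@H]4c4ccc(OC)cc4)c3[C@@H]2c2cc(OC)cc3c2[C@@H](c2cc(OC)cc(OC)c2)[C@H](c2ccc(OC)cc2)O3)cc1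
F11 | step 22 | (2R,3R)-4-{(E)-2-[3,4-bis(tert-butyldimethylsilyloxy)phenyl]ethenyl}-3-(unit DCB)-2-(4-methoxyphenyl)-2,3-dihydrobenzofuran-6-ol | COc1ccc([C@H]2Oc3cc(OC)cc([C@@H]4c5c(/C=C/c6ccc(O[Si](C)(C)C(C)(C)C)c(O[Si](C)(C)C(C)(C)C)c6)cc(O)cc5O[C@H]4c4ccc(OC)cc4)c3[C@@H]2c2cc(OC)cc3c2[C@@H](c2cc(OC)cc(OC)c2)[C@H](c2ccc(OC)cc2)O3)cc1
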